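**Retrosynthetic overview**

1. Numbering (briarane): C1 quaternary carbon (C15 methyl); C2 CH–O-propanoyl; C3, C4 CH2; C5 (C16 methyl)=C6; C7 lactone O–CH; C8 butenolide β-carbon; C9 CH2; C10 ring-fusion CH; C11 (C20 methyl)=C12; C13 CH2; C14 CH–OAc; C17 butenolide α-carbon (C18 methyl); C19 lactone C=O. Rings: cyclohexene (C1, C10–C14), ten-membered ring (C1–C10), butenolide.
2. Enabling feature: the chain C12–C13–C14–C1–C2, with oxygen on C14 and C2 on either side of the methyl-bearing quaternary C1, is a masked 2-methylcyclopentane-1,3-dione. With C2 and C12 joined as a cyclopentene, the cyclohexene is its ring-rearranged isomer, so one metathesis event makes C11=C12, opens the sacrificial five-membered ring and unveils C2 as a vinyl handle.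
3. Disconnections (retro): C7–C8 with the lactone C–O bond (Nozaki–Hiyama–Kishi closure, lactonisation in the same flask); C3–C4 (ketone enolate alkylation); the C2 carbinol (1,3-anti Evans–Tishchenko reduction from O14); C11=C12 (ring-rearrangement metathesis); C1–C10 (Claisen rearrangement on the cyclopentene, relayed from one CBS-derived carbinol, C14).
4. Ring order (forward): sacrificial cyclopentene from the dione, then the cyclohexene (key step), then the ten-membered ring and the butenolide together in the last step.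

Key step: step 10

Remark: C17 in the β-keto ester intermediates is an epimer mixture that is erased when the enol triflate is formed; the configuration at C7 rests on substrate control in the last step and is the least certain stereochemical element.

Step 1
Reactants: 1 3-[(4-methoxybenzyl)oxy]propan-1-ol
Product: 2 3-[(4-methoxybenzyl)oxy]propanal
Conditions: TEMPO (10 mol%), PhI(OAc)2 (1.1 equiv), CH2Cl2, rt
Reagents that add atoms: none
Why: Oxoammonium (TEMPO) oxidation of a primary alcohol should stop at the aldehyde and leave the PMB ether untouched; no stereocentre is involved.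

Step 2
Reactants: 2 3-[(4-methoxybenzyl)oxy]propanal
Product: 3 ethyl (2Z)-5-[(4-methoxybenzyl)oxy]-2-methylpent-2-enoate
Conditions: ethyl 2-[bis(2,2,2-trifluoroethoxy)phosphoryl]propanoate, KHMDS, 18-crown-6, THF, −78 °C
Reagents that add atoms: ethyl 2-[bis(2,2,2-trifluoroethoxy)phosphoryl]propanoate, CCOC(=O)C(C)P(=O)(OCC(F)(F)F)OCC(F)(F)F
Why: Still–Gennari olefination under dissociating conditions should give the kinetically controlled Z enoate, which fixes the cis relation between C9 and the future O–CH2 carbon that the Claisen step needs.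

Step 3
Reactants: 3 ethyl (2Z)-5-[(4-methoxybenzyl)oxy]-2-methylpent-2-enoate
Product: 4 (2Z)-5-[(4-methoxybenzyl)oxy]-2-methylpent-2-en-1-ol
Conditions: DIBAL-H (2.5 equiv), CH2Cl2, −78 to 0 °C; Rochelle salt work-up
Reagents that add atoms: none
Why: DIBAL-H 1,2-reduction of the enoate should give the allylic alcohol with the Z geometry retained.

Step 4
Reactants: 5 2-methylcyclopentane-1,3-dione
Product: 6 3-iodo-2-methylcyclopent-2-en-1-one
Conditions: PPh3, I2, Et3N, MeCN, rt to 60 °C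
Reagents that add atoms: iodine, II
Why: O-Phosphonium activation of the enol followed by addition–elimination of iodide is the standard conversion of a cyclic 1,3-dione into a β-iodo enone.

Step 5
Reactants: 6 3-iodo-2-methylcyclopent-2-en-1-one
Product: 7 (1S)-3-iodo-2-methylcyclopent-2-en-1-ol
Conditions: (R)-2-methyl-CBS-oxazaborolidine (15 mol%), BH3·SMe2 (0.7 equiv), THF, −20 °C; MeOH quench
Reagents that add atoms: none
Why: Corey–Bakshi–Shibata reduction, in which the (R)-catalyst reads the α-methylvinyl flank as large and the C13 methylene as small, should deliver hydride to give the S carbinol (C14).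

Step 6
Reactants: 7 (1S)-3-iodo-2-methylcyclopent-2-en-1-ol
Product: 8 tert-butyl{[(1S)-3-iodo-2-methylcyclopent-2-en-1-yl]oxy}dimethylsilane
Conditions: TBSCl, imidazole, DMF, rt
Reagents that add atoms: tert-butyl(chloro)dimethylsilane, CC(C)(C)[Si](C)(C)Cl
Why: Standard silylation of the secondary alcohol installs the bulky ether that shields one face of the ring in the next step.

Step 7
Reactants: 8 tert-butyl{[(1S)-3-iodo-2-methylcyclopent-2-en-1-yl]oxy}dimethylsilane and 4 (2Z)-5-[(4-methoxybenzyl)oxy]-2-methylpent-2-en-1-ol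
Product: 10 (2R,3S)-3-[(tert-butyldimethylsilyl)oxy]-2-{(3S)-1-[(4-methoxybenzyl)oxy]-4-methylpent-4-en-3-yl}-2-methylcyclopentan-1-one, via allyl vinyl ether 9 (not isolated)
Conditions: CuI (10 mol%), 3,4,7,8-tetramethyl-1,10-phenanthroline (20 mol%), Cs2CO3 (2 equiv), o-xylene, 120 °C, sealed tube
Reagents that add atoms: none
Why: Copper-catalysed vinyl C–O coupling followed in the same flask by Claisen rearrangement should transfer the allyl unit to C1 on the face anti to the C14 silyl ether (sets C1), while the chair transition state with the Z olefin (C9 pseudo-axial) sets C10.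

Step 8
Reactants: 10 (2R,3S)-3-[(tert-butyldimethylsilyl)oxy]-2-{(3S)-1-[(4-methoxybenzyl)oxy]-4-methylpent-4-en-3-yl}-2-methylcyclopentan-1-one
Product: 12 (4S,5R)-4-[(tert-butyldimethylsilyl)oxy]-5-{(3S)-1-[(4-methoxybenzyl)oxy]-4-methylpent-4-en-3-yl}-5-methylcyclopent-1-en-1-yl trifluoromethanesulfonate, via potassium enolate 11 (not isolated)
Conditions: KHMDS, THF, −78 °C; then PhNTf2, −78 to 0 °C
Reagents that add atoms: potassium bis(trimethylsilyl)amide, [K+].C[Si](C)(C)[N-][Si](C)(C)C (potassium in 11 only); N-phenylbis(trifluoromethanesulfonimide), O=S(=O)(N(c1ccccc1)S(=O)(=O)C(F)(F)F)C(F)(F)F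
Why: Enolisation can occur only towards C12 because C1 is quaternary, and O-sulfonylation of the enolate gives the enol triflate without touching a stereocentre.

Step 9
Reactants: 12 (4S,5R)-4-[(tert-butyldimethylsilyl)oxy]-5-{(3S)-1-[(4-methoxybenzyl)oxy]-4-methylpent-4-en-3-yl}-5-methylcyclopent-1-en-1-yl trifluoromethanesulfonate
Product: 13 tert-butyl{[(1S,2R)-2-{(3S)-1-[(4-methoxybenzyl)oxy]-4-methylpent-4-en-3-yl}-2-methylcyclopent-3-en-1-yl]oxy}dimethylsilane
Conditions: Pd(OAc)2 (5 mol%), PPh3 (10 mol%), HCO2H, Bu3N, DMF, 60 °C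
Reagents that add atoms: none
Why: Palladium-catalysed formate reduction of the enol triflate replaces OTf by H and should leave the isopropenyl group alone, giving the cis-disubstituted C2=C12 cyclopentene.

Step 10
Reactants: 13 tert-butyl{[(1S,2R)-2-{(3S)-1-[(4-methoxybenzyl)oxy]-4-methylpent-4-en-3-yl}-2-methylcyclopent-3-en-1-yl]oxy}dimethylsilane
Product: 14 tert-butyl{[(1S,5S,6R)-6-ethenyl-5-{2-[(4-methoxybenzyl)oxy]ethyl}-4,6-dimethylcyclohex-3-en-1-yl]oxy}dimethylsilane
Conditions: second-generation Hoveyda–Grubbs catalyst RuCl2(H2IMes)(=CH–C6H4-2-OiPr) (5 mol%), toluene (0.01 M), 60 °C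
Reagents that add atoms: none
Why: The ruthenium methylidene that carries the chain adds to the strained cis C2=C12 bond with ruthenium on the less hindered C12 (methylene to C2, next to quaternary C1), opening the five-membered ring to a C12 alkylidene that is trapped by the 1,1-disubstituted C11 olefin through a ruthenacyclobutane, which forms C11=C12 and releases the methylidene again. The closest known reaction type is ring-rearrangement metathesis (ring-opening/ring-closing metathesis) of cyclopentenes that carry a tethered olefin. The only ring closed is the cyclohexene C1–C10–C11=C12–C13–C14, by ring-closing metathesis; closure of a C2 alkylidene onto C11 would give a cyclobutene and does not compete. No stereocentre is created or touched: C14, C1 and C10, set on the cyclopentane in steps 5 and 7, are carried unchanged into the six-membered ring. The selectivity needed is directional (cyclopentene to cyclohexene, not back and not to oligomers), and it is secured by the loss of roughly 4 kcal/mol of ring strain and by the fact that both new olefins, a vinyl group on a quaternary carbon and a trisubstituted ring alkene, are inert to the catalyst.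

Step 11
Reactants: 14 tert-butyl{[(1S,5S,6R)-6-ethenyl-5-{2-[(4-methoxybenzyl)oxy]ethyl}-4,6-dimethylcyclohex-3-en-1-yl]oxy}dimethylsilane
Product: 15 1-[(1R,2S,6S)-6-[(tert-butyldimethylsilyl)oxy]-2-{2-[(4-methoxybenzyl)oxy]ethyl}-1,3-dimethylcyclohex-3-en-1-yl]ethan-1-one
Conditions: PdCl2(quinox) (5 mol%; quinox = 2-(4,5-dihydro-1,3-oxazol-2-yl)quinoline), AgSbF6 (12 mol%), aq. tBuOOH (12 equiv), CH2Cl2, 0 °C to rt
Reagents that add atoms: tert-butyl hydroperoxide, CC(C)(C)OO
Why: Wacker-type oxidation with a cationic palladium catalyst should be Markovnikov-selective and confined to the monosubstituted vinyl group, giving the methyl ketone whose methyl carbon becomes C3.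

Step 12
Reactants: 16 prop-2-yn-1-ol
Product: 18 (2Z)-3-iodo-2-methylprop-2-en-1-ol, via vinylmagnesium alkoxide 17 (not isolated)
Conditions: MeMgBr (2.5 equiv), CuI (10 mol%), THF, −10 °C to rt; then I2, −40 to 0 °C
Reagents that add atoms: methylmagnesium bromide, C[Mg]Br; iodine, II
Why: Copper-catalysed anti-carbomagnesiation directed by the magnesium alkoxide, then iodinolysis with retention, should give the Z vinyl iodide.

Step 13
Reactants: 18 (2Z)-3-iodo-2-methylprop-2-en-1-ol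
Product: 19 (1Z)-3-bromo-1-iodo-2-methylprop-1-ene
Conditions: CBr4, PPh3, CH2Cl2, 0 °C
Reagents that add atoms: tetrabromomethane, BrC(Br)(Br)Br
Why: Appel bromination of the primary allylic alcohol under neutral conditions should preserve the olefin geometry.

Step 14
Reactants: 15 1-[(1R,2S,6S)-6-[(tert-butyldimethylsilyl)oxy]-2-{2-[(4-methoxybenzyl)oxy]ethyl}-1,3-dimethylcyclohex-3-en-1-yl]ethan-1-one and 19 (1Z)-3-bromo-1-iodo-2-methylprop-1-ene
Product: 21 (4Z)-1-[(1R,2S,6S)-6-[(tert-butyldimethylsilyl)oxy]-2-{2-[(4-methoxybenzyl)oxy]ethyl}-1,3-dimethylcyclohex-3-en-1-yl]-5-iodo-4-methylpent-4-en-1-one, via lithium enolate 20 (not isolated)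
Conditions: LDA (1.1 equiv), THF, −78 °C; then 19 (1.5 equiv), DMPU, −78 to −30 °C
Reagents that add atoms: lithium diisopropylamide, [Li+].CC(C)[N-]C(C)C (lithium in 20 only)
Why: The methyl group is the only enolisable position of the ketone, and SN2 alkylation of its lithium enolate with the allylic bromide forms C3–C4.

Step 15
Reactants: 21 (4Z)-1-[(1R,2S,6S)-6-[(tert-butyldimethylsilyl)oxy]-2-{2-[(4-methoxybenzyl)oxy]ethyl}-1,3-dimethylcyclohex-3-en-1-yl]-5-iodo-4-methylpent-4-en-1-one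
Product: 22 (4Z)-1-[(1R,2S,6S)-6-hydroxy-2-{2-[(4-methoxybenzyl)oxy]ethyl}-1,3-dimethylcyclohex-3-en-1-yl]-5-iodo-4-methylpent-4-en-1-one
Conditions: HF·pyridine, pyridine/THF, 0 °C to rt
Reagents that add atoms: none
Why: Acidic fluoride desilylation frees the C14 hydroxyl while avoiding the basic conditions that could open the β-hydroxy ketone by retro-aldol cleavage; PMB ether and vinyl iodide should survive.

Step 16
Reactants: 22 (4Z)-1-[(1R,2S,6S)-6-hydroxy-2-{2-[(4-methoxybenzyl)oxy]ethyl}-1,3-dimethylcyclohex-3-en-1-yl]-5-iodo-4-methylpent-4-en-1-one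
Product: 23 (1S,5S,6S)-6-[(1S,4Z)-1-hydroxy-5-iodo-4-methylpent-4-en-1-yl]-5-{2-[(4-methoxybenzyl)oxy]ethyl}-4,6-dimethylcyclohex-3-en-1-yl acetate
Conditions: SmI2 (30 mol%), CH3CHO (10 equiv), THF, −10 °C
Reagents that add atoms: acetaldehyde, CC=O
Why: Evans–Tishchenko reduction, in which the samarium-bound hemiacetal on O14 delivers hydride to the C2 ketone through a chair transition state, should give the 1,3-anti (2S) alcohol and leave the acetate on O14.

Step 17
Reactants: 23 (1S,5S,6S)-6-[(1S,4Z)-1-hydroxy-5-iodo-4-methylpent-4-en-1-yl]-5-{2-[(4-methoxybenzyl)oxy]ethyl}-4,6-dimethylcyclohex-3-en-1-yl acetate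
Product: 24 (1S,5S,6S)-6-[(1S,4Z)-5-iodo-4-methyl-1-(propanoyloxy)pent-4-en-1-yl]-5-{2-[(4-methoxybenzyl)oxy]ethyl}-4,6-dimethylcyclohex-3-en-1-yl acetate
Conditions: (EtCO)2O, DMAP (cat.), Et3N, CH2Cl2, rt
Reagents that add atoms: propanoic anhydride, CCC(=O)OC(=O)CC
Why: DMAP-catalysed acylation of the only free hydroxyl installs the C2 propanoate with the configuration unchanged.

Step 18
Reactants: 24 (1S,5S,6S)-6-[(1S,4Z)-5-iodo-4-methyl-1-(propanoyloxy)pent-4-en-1-yl]-5-{2-[(4-methoxybenzyl)oxy]ethyl}-4,6-dimethylcyclohex-3-en-1-yl acetate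
Product: 25 (1S,5S,6S)-5-(2-hydroxyethyl)-6-[(1S,4Z)-5-iodo-4-methyl-1-(propanoyloxy)pent-4-en-1-yl]-4,6-dimethylcyclohex-3-en-1-yl acetate
Conditions: DDQ, CH2Cl2/pH 7 buffer, 0 °C to rt
Reagents that add atoms: none
Why: Oxidative PMB ether cleavage through the benzylic oxocarbenium ion should spare the esters, both alkenes and the vinyl iodide.

Step 19
Reactants: 25 (1S,5S,6S)-5-(2-hydroxyethyl)-6-[(1S,4Z)-5-iodo-4-methyl-1-(propanoyloxy)pent-4-en-1-yl]-4,6-dimethylcyclohex-3-en-1-yl acetate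
Product: 26 [(1S,5S,6S)-5-acetoxy-6-[(1S,4Z)-5-iodo-4-methyl-1-(propanoyloxy)pent-4-en-1-yl]-2,6-dimethylcyclohex-2-en-1-yl]acetic acid
Conditions: TEMPO (20 mol%), PhI(OAc)2 (2.5 equiv), MeCN/H2O, rt
Reagents that add atoms: water, O
Why: TEMPO/PhI(OAc)2 oxidation in aqueous acetonitrile takes the primary alcohol through the aldehyde hydrate to the carboxylic acid (C8) under conditions the esters tolerate.

Step 20
Reactants: 27 dimethyl 2-methylpropanedioate
Product: 28 potassium 3-methoxy-2-methyl-3-oxopropanoate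
Conditions: KOH (1.0 equiv), MeOH, 0 °C to rt
Reagents that add atoms: potassium hydroxide, [K+].[OH-]
Why: Mono-saponification of the symmetrical diester with one equivalent of hydroxide stops at the half-ester salt because the carboxylate deactivates the second ester.

Step 21
Reactants: 26 [(1S,5S,6S)-5-acetoxy-6-[(1S,4Z)-5-iodo-4-methyl-1-(propanoyloxy)pent-4-en-1-yl]-2,6-dimethylcyclohex-2-en-1-yl]acetic acid and 28 potassium 3-methoxy-2-methyl-3-oxopropanoate
Product: 30 methyl 4-[(1S,5S,6S)-5-acetoxy-6-[(1S,4Z)-5-iodo-4-methyl-1-(propanoyloxy)pent-4-en-1-yl]-2,6-dimethylcyclohex-2-en-1-yl]-2-methyl-3-oxobutanoate (both C17 epimers), via acyl imidazolide 29 (not isolated)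
Conditions: CDI, THF, rt; then 28, MgCl2, Et3N, MeCN, rt to 40 °C; aq. HCl work-up
Reagents that add atoms: 1,1'-carbonyldiimidazole, O=C(n1ccnc1)n1ccnc1 (its imidazolyl group is present in 29 only)
Why: Decarboxylative Claisen condensation of the magnesium malonate half-ester with the acyl imidazolide (Masamune conditions) builds C8–C17–C19 under near-neutral conditions that spare the acetate and propanoate.

Step 22
Reactants: 30 methyl 4-[(1S,5S,6S)-5-acetoxy-6-[(1S,4Z)-5-iodo-4-methyl-1-(propanoyloxy)pent-4-en-1-yl]-2,6-dimethylcyclohex-2-en-1-yl]-2-methyl-3-oxobutanoate (both C17 epimers)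
Product: 31 methyl 4-[(1S,5S,6S)-5-acetoxy-2,6-dimethyl-6-[(1S,4Z)-4-methyl-6-oxo-1-(propanoyloxy)hex-4-en-1-yl]cyclohex-2-en-1-yl]-2-methyl-3-oxobutanoate (both C17 epimers)
Conditions: Pd(PPh3)4 (5 mol%), CO (3 atm), Bu3SnH (slow addition), THF, 50 °C
Reagents that add atoms: carbon monoxide, [C-]#[O+]
Why: Palladium-catalysed reductive carbonylation (oxidative addition of zerovalent palladium to the vinyl iodide, CO insertion, hydride transfer from tin) should give the C7 enal with the Z geometry retained.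

Step 23
Reactants: 31 methyl 4-[(1S,5S,6S)-5-acetoxy-2,6-dimethyl-6-[(1S,4Z)-4-methyl-6-oxo-1-(propanoyloxy)hex-4-en-1-yl]cyclohex-2-en-1-yl]-2-methyl-3-oxobutanoate (both C17 epimers)
Product: 33 methyl (2Z)-4-[(1S,5S,6S)-5-acetoxy-2,6-dimethyl-6-[(1S,4Z)-4-methyl-6-oxo-1-(propanoyloxy)hex-4-en-1-yl]cyclohex-2-en-1-yl]-2-methyl-3-{[(trifluoromethyl)sulfonyl]oxy}but-2-enoate, via sodium enolate 32 (not isolated)
Conditions: NaH (1.05 equiv), THF, 0 °C; then PhNTf2, 0 °C to rt
Reagents that add atoms: sodium hydride, [Na+].[H-] (sodium in 32 only); N-phenylbis(trifluoromethanesulfonimide), O=S(=O)(N(c1ccccc1)S(=O)(=O)C(F)(F)F)C(F)(F)F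
Why: The β-keto ester is by far the most acidic site, and O-sulfonylation of its chelated sodium Z-enolate should give the Z enol triflate with OTf cis to the ester, which also erases the C17 epimers.

Step 24
Reactants: 33 methyl (2Z)-4-[(1S,5S,6S)-5-acetoxy-2,6-dimethyl-6-[(1S,4Z)-4-methyl-6-oxo-1-(propanoyloxy)hex-4-en-1-yl]cyclohex-2-en-1-yl]-2-methyl-3-{[(trifluoromethyl)sulfonyl]oxy}but-2-enoate
Product: 35 (1S,2S,5Z,7S,10S,14S)-14-acetoxy-2-(propanoyloxy)briara-5,8(17),11-trien-19,7-olide (target CNP0112230.2; numbering as in the overview), via seco hydroxy ester 34 (not isolated)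
Conditions: CrCl2 (10 equiv), NiCl2 (5 mol%), DMF, rt, 2 mM; aq. NH4Cl work-up
Reagents that add atoms: none
Why: Intramolecular Nozaki–Hiyama–Kishi addition of the C8 alkenylchromium (from the enol triflate) to the C7 aldehyde closes the ten-membered ring, the C7 alkoxide cis to the ester lactonises to the butenolide, and C7 is set by macrocyclic substrate control, expected but not assured to favour 7S.

**Compound list**

1 | 3-[(4-methoxybenzyl)oxy]propan-1-ol | COc1ccc(COCCCO)cc1 | starting material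
2 | 3-[(4-methoxybenzyl)oxy]propanal | COc1ccc(COCCC=O)cc1 | intermediate
3 | ethyl (2Z)-5-[(4-methoxybenzyl)oxy]-2-methylpent-2-enoate | COc1ccc(COCC/C=C(/C)C(=O)OCC)cc1 | intermediate
4 | (2Z)-5-[(4-methoxybenzyl)oxy]-2-methylpent-2-en-1-ol | COc1ccc(COCC/C=C(/C)CO)cc1 | intermediate
5 | 2-methylcyclopentane-1,3-dione | CC1C(=O)CCC1=O | starting material
6 | 3-iodo-2-methylcyclopent-2-en-1-one | CC1=C(I)CCC1=O | intermediate
7 | (1S)-3-iodo-2-methylcyclopent-2-en-1-ol | CC1=C(I)CC[C@@H]1O | intermediate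
8 | tert-butyl{[(1S)-3-iodo-2-methylcyclopent-2-en-1-yl]oxy}dimethylsilane | CC1=C(I)CC[C@@H]1O[Si](C)(C)C(C)(C)C | intermediate
9 | tert-butyl{[(1S)-3-{[(2Z)-5-[(4-methoxybenzyl)oxy]-2-methylpent-2-en-1-yl]oxy}-2-methylcyclopent-2-en-1-yl]oxy}dimethylsilane (allyl vinyl ether) | COc1ccc(COCC/C=C(/C)COC2=C(C)[C@@H](O[Si](C)(C)C(C)(C)C)CC2)cc1 | intermediate
10 | (2R,3S)-3-[(tert-butyldimethylsilyl)oxy]-2-{(3S)-1-[(4-methoxybenzyl)oxy]-4-methylpent-4-en-3-yl}-2-methylcyclopentan-1-one | COc1ccc(COCC[C@@H](C(C)=C)[C@@]2(C)C(=O)CC[C@@H]2O[Si](C)(C)C(C)(C)C)cc1 | intermediate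
11 | potassium (4S,5R)-4-[(tert-butyldimethylsilyl)oxy]-5-{(3S)-1-[(4-methoxybenzyl)oxy]-4-methylpent-4-en-3-yl}-5-methylcyclopent-1-en-1-olate | COc1ccc(COCC[C@@H](C(C)=C)[C@@]2(C)C(O[K])=CC[C@@H]2O[Si](C)(C)C(C)(C)C)cc1 | intermediate
12 | (4S,5R)-4-[(tert-butyldimethylsilyl)oxy]-5-{(3S)-1-[(4-methoxybenzyl)oxy]-4-methylpent-4-en-3-yl}-5-methylcyclopent-1-en-1-yl trifluoromethanesulfonate | COc1ccc(COCC[C@@H](C(C)=C)[C@@]2(C)C(OS(=O)(=O)C(F)(F)F)=CC[C@@H]2O[Si](C)(C)C(C)(C)C)cc1 | intermediate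
13 | tert-butyl{[(1S,2R)-2-{(3S)-1-[(4-methoxybenzyl)oxy]-4-methylpent-4-en-3-yl}-2-methylcyclopent-3-en-1-yl]oxy}dimethylsilane | COc1ccc(COCC[C@@H](C(C)=C)[C@@]2(C)C=CC[C@@H]2O[Si](C)(C)C(C)(C)C)cc1 | intermediate
14 | tert-butyl{[(1S,5S,6R)-6-ethenyl-5-{2-[(4-methoxybenzyl)oxy]ethyl}-4,6-dimethylcyclohex-3-en-1-yl]oxy}dimethylsilane | COc1ccc(COCC[C@H]2C(C)=CC[C@H](O[Si](C)(C)C(C)(C)C)[C@@]2(C=C)C)cc1 | intermediate
15 | 1-[(1R,2S,6S)-6-[(tert-butyldimethylsilyl)oxy]-2-{2-[(4-methoxybenzyl)oxy]ethyl}-1,3-dimethylcyclohex-3-en-1-yl]ethan-1-one | COc1ccc(COCC[C@H]2C(C)=CC[C@H](O[Si](C)(C)C(C)(C)C)[C@@]2(C(C)=O)C)cc1 | intermediate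
16 | prop-2-yn-1-ol | C#CCO | starting material
17 | bromo{(1Z)-3-[(bromomagnesio)oxy]-2-methylprop-1-en-1-yl}magnesium | Br[Mg]OC/C(C)=C\[Mg]Br | intermediate
18 | (2Z)-3-iodo-2-methylprop-2-en-1-ol | OC/C(C)=C\I | intermediate
19 | (1Z)-3-bromo-1-iodo-2-methylprop-1-ene | BrC/C(C)=C\I | intermediate
20 | lithium 1-[(1R,2S,6S)-6-[(tert-butyldimethylsilyl)oxy]-2-{2-[(4-methoxybenzyl)oxy]ethyl}-1,3-dimethylcyclohex-3-en-1-yl]ethen-1-olate | COc1ccc(COCC[C@H]2C(C)=CC[C@H](O[Si](C)(C)C(C)(C)C)[C@@]2(C(=C)O[Li])C)cc1 | intermediate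
21 | (4Z)-1-[(1R,2S,6S)-6-[(tert-butyldimethylsilyl)oxy]-2-{2-[(4-methoxybenzyl)oxy]ethyl}-1,3-dimethylcyclohex-3-en-1-yl]-5-iodo-4-methylpent-4-en-1-one | COc1ccc(COCC[C@H]2C(C)=CC[C@H](O[Si](C)(C)C(C)(C)C)[C@@]2(C(=O)CC/C(C)=C\I)C)cc1 | intermediate
22 | (4Z)-1-[(1R,2S,6S)-6-hydroxy-2-{2-[(4-methoxybenzyl)oxy]ethyl}-1,3-dimethylcyclohex-3-en-1-yl]-5-iodo-4-methylpent-4-en-1-one | COc1ccc(COCC[C@H]2C(C)=CC[C@H](O)[C@@]2(C(=O)CC/C(C)=C\I)C)cc1 | intermediate
23 | (1S,5S,6S)-6-[(1S,4Z)-1-hydroxy-5-iodo-4-methylpent-4-en-1-yl]-5-{2-[(4-methoxybenzyl)oxy]ethyl}-4,6-dimethylcyclohex-3-en-1-yl acetate | COc1ccc(COCC[C@H]2C(C)=CC[C@H](OC(C)=O)[C@@]2([C@@H](O)CC/C(C)=C\I)C)cc1 | intermediate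
24 | (1S,5S,6S)-6-[(1S,4Z)-5-iodo-4-methyl-1-(propanoyloxy)pent-4-en-1-yl]-5-{2-[(4-methoxybenzyl)oxy]ethyl}-4,6-dimethylcyclohex-3-en-1-yl acetate | COc1ccc(COCC[C@H]2C(C)=CC[C@H](OC(C)=O)[C@@]2([C@@H](OC(=O)CC)CC/C(C)=C\I)C)cc1 | intermediate
25 | (1S,5S,6S)-5-(2-hydroxyethyl)-6-[(1S,4Z)-5-iodo-4-methyl-1-(propanoyloxy)pent-4-en-1-yl]-4,6-dimethylcyclohex-3-en-1-yl acetate | OCC[C@H]1C(C)=CC[C@H](OC(C)=O)[C@@]1([C@@H](OC(=O)CC)CC/C(C)=C\I)C | intermediate
26 | [(1S,5S,6S)-5-acetoxy-6-[(1S,4Z)-5-iodo-4-methyl-1-(propanoyloxy)pent-4-en-1-yl]-2,6-dimethylcyclohex-2-en-1-yl]acetic acid | OC(=O)C[C@H]1C(C)=CC[C@H](OC(C)=O)[C@@]1([C@@H](OC(=O)CC)CC/C(C)=C\I)C | intermediate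
27 | dimethyl 2-methylpropanedioate | COC(=O)C(C)C(=O)OC | starting material
28 | potassium 3-methoxy-2-methyl-3-oxopropanoate | [K+].[O-]C(=O)C(C)C(=O)OC | intermediate
29 | (1S,5S,6S)-5-[2-(1H-imidazol-1-yl)-2-oxoethyl]-6-[(1S,4Z)-5-iodo-4-methyl-1-(propanoyloxy)pent-4-en-1-yl]-4,6-dimethylcyclohex-3-en-1-yl acetate (acyl imidazolide of 26) | O=C(C[C@H]1C(C)=CC[C@H](OC(C)=O)[C@@]1([C@@H](OC(=O)CC)CC/C(C)=C\I)C)n1ccnc1 | intermediate
30 | methyl 4-[(1S,5S,6S)-5-acetoxy-6-[(1S,4Z)-5-iodo-4-methyl-1-(propanoyloxy)pent-4-en-1-yl]-2,6-dimethylcyclohex-2-en-1-yl]-2-methyl-3-oxobutanoate (both C17 epimers) | COC(=O)C(C)C(=O)C[C@H]1C(C)=CC[C@H](OC(C)=O)[C@@]1([C@@H](OC(=O)CC)CC/C(C)=C\I)C | intermediate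
31 | methyl 4-[(1S,5S,6S)-5-acetoxy-2,6-dimethyl-6-[(1S,4Z)-4-methyl-6-oxo-1-(propanoyloxy)hex-4-en-1-yl]cyclohex-2-en-1-yl]-2-methyl-3-oxobutanoate (both C17 epimers) | COC(=O)C(C)C(=O)C[C@H]1C(C)=CC[C@H](OC(C)=O)[C@@]1([C@@H](OC(=O)CC)CC/C(C)=C\C=O)C | intermediate
32 | sodium (2Z)-enolate of 31 (C8–ONa cis to the ester) | COC(=O)/C(C)=C(\O[Na])C[C@H]1C(C)=CC[C@H](OC(C)=O)[C@@]1([C@@H](OC(=O)CC)CC/C(C)=C\C=O)C | intermediate
33 | methyl (2Z)-4-[(1S,5S,6S)-5-acetoxy-2,6-dimethyl-6-[(1S,4Z)-4-methyl-6-oxo-1-(propanoyloxy)hex-4-en-1-yl]cyclohex-2-en-1-yl]-2-methyl-3-{[(trifluoromethyl)sulfonyl]oxy}but-2-enoate | COC(=O)/C(C)=C(\OS(=O)(=O)C(F)(F)F)C[C@H]1C(C)=CC[C@H](OC(C)=O)[C@@]1([C@@H](OC(=O)CC)CC/C(C)=C\C=O)C | intermediate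
34 | methyl (2Z)-2-[(1S,2S,5Z,7S,10S,14S)-14-acetoxy-7-hydroxy-1,5,11-trimethyl-2-(propanoyloxy)bicyclo[8.4.0]tetradeca-5,11-dien-8-ylidene]propanoate (seco hydroxy ester; chromium alkoxide in the flask) | CCC(=O)O[C@H]1CC/C(C)=C\[C@H](O)/C(C[C@H]2C(C)=CC[C@H](OC(C)=O)[C@]12C)=C(/C)C(=O)OC | intermediate
35 | (1S,2S,5Z,7S,10S,14S)-14-acetoxy-2-(propanoyloxy)briara-5,8(17),11-trien-19,7-olide (CNP0112230.2) | CCC(=O)O[C@H]1CC/C(C)=C\[C@@H]2OC(=O)C(C)=C2C[C@H]2C(C)=CC[C@H](OC(C)=O)[C@]12C | target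

**Step count and risks**

Total step count: 24. Longest linear sequence: 18 steps (steps 4–11, 14–19 and 21–24 from 5; the same length from 1 through steps 1–3, 7–11, 14–19 and 21–24).

Steps most likely to fail:

Step 24. The closure may be overtaken by intermolecular coupling (oligomerisation) of the strained ten-membered transition state, and the facial selectivity at C7 may be poor or reversed. The fallback closes the ring by a carbonylative Stille coupling and sets C7 afterwards by reagent control. It sets out from 30. Stannylation of the vinyl iodide (Pd(PPh3)4, Me3SnSnMe3) would give the Z vinylstannane F1. NaH and PhNTf2 would convert this into the Z enol triflate F2. Intramolecular carbonylative Stille coupling (Pd(PPh3)4, LiCl, CO, high dilution) would insert C7 as a carbonyl and give the macrocyclic dienone ester F3. Corey–Bakshi–Shibata reduction with the (R)-oxazaborolidine, C8 taken as the large flank, should then give the 7S alcohol 34, which lactonises to 35, where the fallback rejoins the route.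

Step 11. Nucleopalladation at the vinyl group, which sits on a quaternary carbon between two substituted ring carbons, may be too slow or may drift to the anti-Markovnikov aldehyde. The fallback replaces the palladium oxidation by hydration and oxidation. From 14, oxymercuration–demercuration (Hg(OAc)2, THF/H2O; then NaBH4, NaOH), which strongly prefers the monosubstituted alkene and is Markovnikov-selective, would give the secondary alcohol F4 as a mixture of carbinol epimers. Dess–Martin oxidation of F4 returns to 15.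

Step 7. Oxidative addition and C–O bond formation at the hindered, fully substituted vinyl iodide may fail, and the prolonged heating with base may erode the chair selectivity of the rearrangement. The fallback builds the same allyl vinyl ether without copper. From 5 and 4, Mitsunobu O-alkylation (PPh3, DIAD) would give the vinylogous ester F5. Corey–Bakshi–Shibata 1,2-reduction with the (R)-catalyst and catecholborane would give the acid-sensitive allylic alcohol F6, which is silylated at once (TBSCl, imidazole) to 9, isolated in this variant. Thermal Claisen rearrangement of 9 (toluene, 150 °C, sealed tube, trace Et3N) returns to 10.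

Further compounds
F1 | step 24 | methyl 4-[(1S,5S,6S)-5-acetoxy-2,6-dimethyl-6-[(1S,4Z)-4-methyl-1-(propanoyloxy)-5-(trimethylstannyl)pent-4-en-1-yl]cyclohex-2-en-1-yl]-2-methyl-3-oxobutanoate | COC(=O)C(C)C(=O)C[C@H]1C(C)=CC[C@H](OC(C)=O)[C@@]1([C@@H](OC(=O)CC)CC/C(C)=C\[Sn](C)(C)C)C
F2 | step 24 | methyl (2Z)-4-[(1S,5S,6S)-5-acetoxy-2,6-dimethyl-6-[(1S,4Z)-4-methyl-1-(propanoyloxy)-5-(trimethylstannyl)pent-4-en-1-yl]cyclohex-2-en-1-yl]-2-methyl-3-{[(trifluoromethyl)sulfonyl]oxy}but-2-enoate | COC(=O)/C(C)=C(\OS(=O)(=O)C(F)(F)F)C[C@H]1C(C)=CC[C@H](OC(C)=O)[C@@]1([C@@H](OC(=O)CC)CC/C(C)=C\[Sn](C)(C)C)C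
F3 | step 24 | methyl (2Z)-2-[(1S,2S,5Z,10S,14S)-14-acetoxy-1,5,11-trimethyl-7-oxo-2-(propanoyloxy)bicyclo[8.4.0]tetradeca-5,11-dien-8-ylidene]propanoate | CCC(=O)O[C@H]1CC/C(C)=C\C(=O)/C(C[C@H]2C(C)=CC[C@H](OC(C)=O)[C@]12C)=C(/C)C(=O)OC
F4 | step 11 | 1-[(1S,2S,6S)-6-[(tert-butyldimethylsilyl)oxy]-2-{2-[(4-methoxybenzyl)oxy]ethyl}-1,3-dimethylcyclohex-3-en-1-yl]ethan-1-ol (both carbinol epimers) | COc1ccc(COCC[C@H]2C(C)=CC[C@H](O[Si](C)(C)C(C)(C)C)[C@@]2(C(C)O)C)cc1
F5 | step 7 | 3-{[(2Z)-5-[(4-methoxybenzyl)oxy]-2-methylpent-2-en-1-yl]oxy}-2-methylcyclopent-2-en-1-one | COc1ccc(COCC/C=C(/C)COC2=C(C)C(=O)CC2)cc1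
F6 | step 7 | (1S)-3-{[(2Z)-5-[(4-methoxybenzyl)oxy]-2-methylpent-2-en-1-yl]oxy}-2-methylcyclopent-2-en-1-ol | COc1ccc(COCC/C=C(/C)COC2=C(C)[C@@H](O)CC2)cc1
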